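**Strategy.** With the cyclopentenone ring numbered C1 (C=O), C2 (OMe), C3 (aryl), C4 (spiro-epoxide carbon) and C5 (OMe, aryl), the trans C4–O/C5–OMe pair is treated as a masked C4=C5 alkene of a 2-aryl-3-(oxymethyl)cyclopentenone. An enantioselective nickel-catalysed reductive [3+2] cycloaddition of a phenyl α-methoxycinnamate (C1–C3) with an aryl propargyl silyl ether (C4–C5) forms C3–C4 and C1–C5 in one operation and sets a temporary C3–H stereocentre. That centre directs epoxidation of C4=C5; Payne rearrangement with O-methylation then gives the spiro-epoxide and C5–OMe, and dehydrogenation finally erases C3–H while creating the C2=C3 enol ether.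

Key step: step 7

**Remarks on the chemistry**
- Ar′ = 4-[(triisopropylsilyl)oxy]phenyl; TIPS = triisopropylsilyl; TBS = tert-butyldimethylsilyl. Locants C1–C5 are those defined above.
- Compounds 11–15 are drawn with the C2 methoxy group trans to the C3 aryl group (the expected thermodynamic epimer). The C2 epimer would converge on the same product, because C2 becomes sp2 in step 11.
- The enantiomer of the chiral carbene ligand in step 7 is the one that gives the 4R cyclopentenone; it would be assigned by a short screen.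

**Step 1**
Reactants: 1 4-hydroxybenzaldehyde
Product: 2 4-[(triisopropylsilyl)oxy]benzaldehyde
Conditions: TIPSCl, imidazole, DMF, rt
Reagents that add atoms: triisopropylsilyl chloride, CC(C)[Si](Cl)(C(C)C)C(C)C
Why: Imidazole-promoted O-silylation of the phenol; the bulky TIPS ether should resist the basic, oxidising and organometallic steps ahead and leaves with fluoride at the end.

**Step 2**
Reactants: 2 4-[(triisopropylsilyl)oxy]benzaldehyde; 3 methyl 2-(dimethoxyphosphoryl)-2-methoxyacetate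
Product: 4 methyl (2Z)-2-methoxy-3-Ar′-prop-2-enoate
Conditions: NaH, THF, 0 °C to rt
Reagents that add atoms: none
Why: Horner–Wadsworth–Emmons olefination; the Z isomer (aryl trans to the ester) is the thermodynamically preferred product and any E isomer would be removed by chromatography.

**Step 3**
Reactants: 4 methyl (2Z)-2-methoxy-3-Ar′-prop-2-enoate
Product: 5 (2Z)-2-methoxy-3-Ar′-prop-2-enoic acid
Conditions: Me3SnOH, 1,2-dichloroethane, 80 °C; then 1 M HCl
Reagents that add atoms: trimethyltin hydroxide, C[Sn](C)(C)O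
Why: Near-neutral acyl–oxygen ester hydrolysis with Me3SnOH, chosen because it spares the base-labile aryl silyl ether.

**Step 4**
Reactants: 5 (2Z)-2-methoxy-3-Ar′-prop-2-enoic acid
Product: 6 phenyl (2Z)-2-methoxy-3-Ar′-prop-2-enoate
Conditions: phenol, DCC, DMAP (cat.), CH2Cl2, 0 °C to rt
Reagents that add atoms: phenol, Oc1ccccc1
Why: Steglich esterification; the aryl ester supplies the activated acyl group and phenoxide leaving group that the cycloaddition needs.

**Step 5**
Reactants: 7 4-iodophenol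
Product: 8 (4-iodophenoxy)triisopropylsilane
Conditions: TIPSCl, imidazole, DMF, rt
Reagents that add atoms: triisopropylsilyl chloride, CC(C)[Si](Cl)(C(C)C)C(C)C
Why: Imidazole-promoted O-silylation of the phenol, as in step 1.

**Step 6**
Reactants: 8 (4-iodophenoxy)triisopropylsilane; 9 tert-butyldimethyl(prop-2-yn-1-yloxy)silane
Product: 10 tert-butyldimethyl[(3-Ar′-prop-2-yn-1-yl)oxy]silane
Conditions: Pd(PPh3)2Cl2 (2 mol%), CuI (4 mol%), Et3N, THF, rt
Reagents that add atoms: none
Why: Sonogashira coupling of the aryl iodide with the terminal alkyne under mild conditions that leave both silyl ethers intact.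

**Step 7**
Reactants: 6 phenyl (2Z)-2-methoxy-3-Ar′-prop-2-enoate; 10 tert-butyldimethyl[(3-Ar′-prop-2-yn-1-yl)oxy]silane
Product: 11 (4R,5S)-3-(TBSO-methyl)-5-methoxy-2,4-bis(Ar′)cyclopent-2-en-1-one
Conditions: Ni(cod)2 (10 mol%), L*·HCl (12 mol%), KOt-Bu (12 mol%), Et3B (2.0 equiv), THF/MeOH, 50 °C, slow addition of 10; L* = bulky enantiopure imidazol-2-ylidene with chiral 1-arylethyl side arms
Reagents that add atoms: none
Why: Zerovalent nickel bound to the chiral carbene couples enoate and alkyne by oxidative cyclisation (C3–C4 bond, nickel O-enolate), methanol protonates the enolate carbon C2, and the resulting alkenylnickel adds to the phenyl ester carbonyl and expels phenoxide (C1–C5 bond), after which Et3B returns divalent nickel to the zerovalent state with loss of ethene. The closest known reaction is the nickel-catalysed reductive [3+2] cycloaddition of aryl enoates with alkynes, including its enantioselective carbene-ligand variant; the α-methoxy group on the enoate is the new element. The five-membered ring closes by 5-exo-trig acyl substitution of the C5 alkenylnickel on the ester carbonyl C1. The C3 stereocentre is set in the oxidative cyclisation by the chiral ligand, which selects the enoate face, while C2 is set by protonation and should settle trans to the C3 aryl group by epimerisation (it is removed later). The step needs regioselective alkyne insertion with the aryl-bearing carbon on nickel, which the aryl/alkyl bias of the alkyne should secure, and cross-coupling over alkyne oligomerisation, which the electron-poor phenyl ester and slow alkyne addition should favour.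

**Step 8**
Reactants: 11 (4R,5S)-3-(TBSO-methyl)-5-methoxy-2,4-bis(Ar′)cyclopent-2-en-1-one
Product: 12 (4R,5S)-3-(hydroxymethyl)-5-methoxy-2,4-bis(Ar′)cyclopent-2-en-1-one
Conditions: camphorsulfonic acid (10 mol%), MeOH/CH2Cl2, 0 °C
Reagents that add atoms: none
Why: Acid-catalysed methanolysis cleaves the primary alkyl TBS ether selectively, since aryl TIPS ethers are stable to mild acid.

**Step 9**
Reactants: 12 (4R,5S)-3-(hydroxymethyl)-5-methoxy-2,4-bis(Ar′)cyclopent-2-en-1-one
Product: 13 (1R,3S,4S,5S)-5-(hydroxymethyl)-3-methoxy-1,4-bis(Ar′)-6-oxabicyclo[3.1.0]hexan-2-one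
Conditions: dimethyldioxirane (3 equiv, in acetone), CH2Cl2, 0 °C to rt, dark
Reagents that add atoms: dimethyldioxirane, CC1(C)OO1
Why: Electrophilic dioxirane epoxidation of a 2-aryl enone under neutral conditions (no epimerisation of the γ-benzylic C3–H); oxygen should be delivered to the C4=C5 face anti to the neighbouring C3 aryl group, so C4 and C5 are set from C3.

**Step 10**
Reactants: 13 (1R,3S,4S,5S)-5-(hydroxymethyl)-3-methoxy-1,4-bis(Ar′)-6-oxabicyclo[3.1.0]hexan-2-one
Product: 15 (3R,4R,6S,7S)-4,6-dimethoxy-4,7-bis(Ar′)-1-oxaspiro[2.4]heptan-5-one, via sodium alkoxide 14 (not isolated)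
Conditions: NaH (1.05 equiv), THF, 0 °C, 1 h; then MeI (5 equiv), 0 °C to rt
Reagents that add atoms: iodomethane, CI
Why: Payne rearrangement followed by Williamson methylation: the primary alkoxide attacks C4 from the face opposite the fused epoxide oxygen (3-exo-tet, inversion at C4), which places the new spiro-epoxide oxygen trans to the retained C5–O bond, and the sodium-chelated α-keto tertiary alkoxide, the weaker base of the two, is trapped by MeI.

**Step 11**
Reactants: 15 (3R,4R,6S,7S)-4,6-dimethoxy-4,7-bis(Ar′)-1-oxaspiro[2.4]heptan-5-one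
Product: 18 (3R,4R)-4,6-dimethoxy-4,7-bis(Ar′)-1-oxaspiro[2.4]hept-6-en-5-one, via lithium enolate 16 (not isolated), via sulfilimine adduct 17 (not isolated)
Conditions: LDA (1.2 equiv), THF, −78 °C; then N-tert-butylbenzenesulfinimidoyl chloride (1.3 equiv), −78 °C
Reagents that add atoms: none
Why: Mukaiyama dehydrogenation: the lithium enolate at C2 (the only enolisable α-carbon) is sulfinimidoylated anti to the C3 aryl group and the adduct undergoes syn-elimination with the cis C3–H, which creates the C2=C3 enol ether and erases the temporary C2 and C3 stereocentres.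

**Step 12**
Reactants: 18 (3R,4R)-4,6-dimethoxy-4,7-bis(Ar′)-1-oxaspiro[2.4]hept-6-en-5-one
Product: 19 (3R,4R)-4,7-bis(4-hydroxyphenyl)-4,6-dimethoxy-1-oxaspiro[2.4]hept-6-en-5-one
Conditions: TBAF (2.5 equiv), AcOH (2.5 equiv), THF, 0 °C
Reagents that add atoms: none
Why: Fluoride cleavage of both aryl TIPS ethers, buffered with acetic acid so that the vinyl epoxide and the benzylic C5 methyl ether should survive.

**Compound list**
1 | 4-hydroxybenzaldehyde | O=Cc1ccc(O)cc1 | starting material
2 | 4-[(triisopropylsilyl)oxy]benzaldehyde | O=Cc1ccc(O[Si](C(C)C)(C(C)C)C(C)C)cc1 | intermediate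
3 | methyl 2-(dimethoxyphosphoryl)-2-methoxyacetate | COC(C(=O)OC)P(=O)(OC)OC | starting material
4 | methyl (2Z)-2-methoxy-3-{4-[(triisopropylsilyl)oxy]phenyl}prop-2-enoate | CO/C(=C\c1ccc(O[Si](C(C)C)(C(C)C)C(C)C)cc1)C(=O)OC | intermediate
5 | (2Z)-2-methoxy-3-{4-[(triisopropylsilyl)oxy]phenyl}prop-2-enoic acid | CO/C(=C\c1ccc(O[Si](C(C)C)(C(C)C)C(C)C)cc1)C(=O)O | intermediate
6 | phenyl (2Z)-2-methoxy-3-{4-[(triisopropylsilyl)oxy]phenyl}prop-2-enoate | CO/C(=C\c1ccc(O[Si](C(C)C)(C(C)C)C(C)C)cc1)C(=O)Oc1ccccc1 | intermediate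
7 | 4-iodophenol | Oc1ccc(I)cc1 | starting material
8 | (4-iodophenoxy)triisopropylsilane | CC(C)[Si](Oc1ccc(I)cc1)(C(C)C)C(C)C | intermediate
9 | tert-butyldimethyl(prop-2-yn-1-yloxy)silane | C#CCO[Si](C)(C)C(C)(C)C | starting material
10 | tert-butyldimethyl[(3-{4-[(triisopropylsilyl)oxy]phenyl}prop-2-yn-1-yl)oxy]silane | CC(C)[Si](Oc1ccc(C#CCO[Si](C)(C)C(C)(C)C)cc1)(C(C)C)C(C)C | intermediate
11 | (4R,5S)-3-({[tert-butyl(dimethyl)silyl]oxy}methyl)-5-methoxy-2,4-bis{4-[(triisopropylsilyl)oxy]phenyl}cyclopent-2-en-1-one | CO[C@H]1[C@H](c2ccc(O[Si](C(C)C)(C(C)C)C(C)C)cc2)C(CO[Si](C)(C)C(C)(C)C)=C(c2ccc(O[Si](C(C)C)(C(C)C)C(C)C)cc2)C1=O | intermediate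
12 | (4R,5S)-3-(hydroxymethyl)-5-methoxy-2,4-bis{4-[(triisopropylsilyl)oxy]phenyl}cyclopent-2-en-1-one | CO[C@H]1[C@H](c2ccc(O[Si](C(C)C)(C(C)C)C(C)C)cc2)C(CO)=C(c2ccc(O[Si](C(C)C)(C(C)C)C(C)C)cc2)C1=O | intermediate
13 | (1R,3S,4S,5S)-5-(hydroxymethyl)-3-methoxy-1,4-bis{4-[(triisopropylsilyl)oxy]phenyl}-6-oxabicyclo[3.1.0]hexan-2-one (epoxide oxygen anti to the C4 aryl group) | CO[C@H]1[C@H](c2ccc(O[Si](C(C)C)(C(C)C)C(C)C)cc2)[C@@]2(CO)O[C@@]2(c2ccc(O[Si](C(C)C)(C(C)C)C(C)C)cc2)C1=O | intermediate
14 | sodium (3R,4R,6S,7S)-6-methoxy-5-oxo-4,7-bis{4-[(triisopropylsilyl)oxy]phenyl}-1-oxaspiro[2.4]heptan-4-olate (Payne alkoxide, not isolated) | CO[C@H]1[C@H](c2ccc(O[Si](C(C)C)(C(C)C)C(C)C)cc2)[C@@]2(CO2)[C@]([O-])(c2ccc(O[Si](C(C)C)(C(C)C)C(C)C)cc2)C1=O.[Na+] | intermediate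
15 | (3R,4R,6S,7S)-4,6-dimethoxy-4,7-bis{4-[(triisopropylsilyl)oxy]phenyl}-1-oxaspiro[2.4]heptan-5-one | CO[C@H]1[C@H](c2ccc(O[Si](C(C)C)(C(C)C)C(C)C)cc2)[C@@]2(CO2)[C@](OC)(c2ccc(O[Si](C(C)C)(C(C)C)C(C)C)cc2)C1=O | intermediate
16 | lithium enolate of 15 (C5 enolate oxygen, C5=C6 double bond in spiro numbering; not isolated) | COC=1[C@H](c2ccc(O[Si](C(C)C)(C(C)C)C(C)C)cc2)[C@@]2(CO2)[C@](OC)(c2ccc(O[Si](C(C)C)(C(C)C)C(C)C)cc2)C=1[O-].[Li+] | intermediate
17 | (3R,4R,6S,7R)-6-(N-tert-butyl-S-phenylsulfinimidoyl)-4,6-dimethoxy-4,7-bis{4-[(triisopropylsilyl)oxy]phenyl}-1-oxaspiro[2.4]heptan-5-one (sulfur anti to the C7 aryl group, either configuration at sulfur; not isolated) | CO[C@]1(S(=NC(C)(C)C)c3ccccc3)[C@H](c2ccc(O[Si](C(C)C)(C(C)C)C(C)C)cc2)[C@@]2(CO2)[C@](OC)(c2ccc(O[Si](C(C)C)(C(C)C)C(C)C)cc2)C1=O | intermediate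
18 | (3R,4R)-4,6-dimethoxy-4,7-bis{4-[(triisopropylsilyl)oxy]phenyl}-1-oxaspiro[2.4]hept-6-en-5-one | COC1=C(c2ccc(O[Si](C(C)C)(C(C)C)C(C)C)cc2)[C@@]2(CO2)[C@](OC)(c2ccc(O[Si](C(C)C)(C(C)C)C(C)C)cc2)C1=O | intermediate
19 | (3R,4R)-4,7-bis(4-hydroxyphenyl)-4,6-dimethoxy-1-oxaspiro[2.4]hept-6-en-5-one | COC1=C(c2ccc(O)cc2)[C@@]2(CO2)[C@](OC)(c2ccc(O)cc2)C1=O | target

**Step count.** Total: 12 steps. Longest linear sequence: 10 steps (1–4, then 7–12).

**Steps most likely to fail**

1. Step 7. Oxidative cyclisation of the α-methoxy-substituted, more electron-rich enoate at zerovalent nickel may be too slow, so that alkyne oligomerisation takes over, or the extra α-substituent may erode facial control by the ligand. The fallback sets out from 8 and returns at 11, and takes the methoxy group out of the cycloaddition. Heck coupling of 8 with phenyl acrylate (Pd(OAc)2, P(o-tol)3, Et3N, DMF, 90 °C) should give phenyl (2E)-3-{4-[(triisopropylsilyl)oxy]phenyl}prop-2-enoate F1, which belongs exactly to the substrate class for which the enantioselective nickel cycloaddition is established. Reaction of F1 with alkyne 10 under the conditions of step 7 should give (4R)-3-({[tert-butyl(dimethyl)silyl]oxy}methyl)-2,4-bis{4-[(triisopropylsilyl)oxy]phenyl}cyclopent-2-en-1-one F2. Kinetic α′-deprotonation (LDA, THF, −78 °C) and hydroxylation of the cross-conjugated enolate with 3-phenyl-2-(phenylsulfonyl)oxaziridine anti to the aryl group should give (4R,5S)-3-({[tert-butyl(dimethyl)silyl]oxy}methyl)-5-hydroxy-2,4-bis{4-[(triisopropylsilyl)oxy]phenyl}cyclopent-2-en-1-one F3, and O-methylation (MeI, Ag2O) then gives 11.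

2. Step 10. The Payne equilibrium may not lie far enough toward the tertiary α-keto alkoxide, so that the faster-reacting primary alkoxide, or a trace of the C2 enolate, is methylated instead. The fallback sets out from 13 and returns at 15, and separates the two events. Substoichiometric NaH (0.1 equiv, THF, 0 °C to rt) lets the epoxy alcohols equilibrate by alkoxide chain transfer. After a neutral quench the α-ketol (3R,4R,6S,7S)-4-hydroxy-6-methoxy-4,7-bis{4-[(triisopropylsilyl)oxy]phenyl}-1-oxaspiro[2.4]heptan-5-one F4 is isolated, with recovered 13 recycled. F4 is then methylated under neutral Purdie conditions (MeI, Ag2O, CH2Cl2, dark), where neither alkoxide nor enolate is present, to give 15.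

3. Step 9. Oxygen transfer to the electron-poor, fully substituted alkene may be slow enough for over-oxidation of the free primary allylic alcohol or of the silyloxyarenes to compete. The fallback sets out from 11 and returns at 13; it reverses the electronic demand and keeps the alcohol masked. Weitz–Scheffer epoxidation of silyl ether 11 (t-BuOOH, catalytic benzyltrimethylammonium hydroxide, THF, 0 °C) proceeds by conjugate addition of the peroxide anion at C4 anti to the C3 aryl group and enolate closure. It should give (1R,3S,4S,5S)-5-({[tert-butyl(dimethyl)silyl]oxy}methyl)-3-methoxy-1,4-bis{4-[(triisopropylsilyl)oxy]phenyl}-6-oxabicyclo[3.1.0]hexan-2-one F5. HF·pyridine buffered with pyridine (THF, 0 °C) then removes the primary silyl ether and gives 13.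

**Further compounds**
F1 | step 7 | phenyl (2E)-3-{4-[(triisopropylsilyl)oxy]phenyl}prop-2-enoate | O=C(/C=C/c1ccc(O[Si](C(C)C)(C(C)C)C(C)C)cc1)Oc1ccccc1
F2 | step 7 | (4R)-3-({[tert-butyl(dimethyl)silyl]oxy}methyl)-2,4-bis{4-[(triisopropylsilyl)oxy]phenyl}cyclopent-2-en-1-one | C1[C@H](c2ccc(O[Si](C(C)C)(C(C)C)C(C)C)cc2)C(CO[Si](C)(C)C(C)(C)C)=C(c2ccc(O[Si](C(C)C)(C(C)C)C(C)C)cc2)C1=O
F3 | step 7 | (4R,5S)-3-({[tert-butyl(dimethyl)silyl]oxy}methyl)-5-hydroxy-2,4-bis{4-[(triisopropylsilyl)oxy]phenyl}cyclopent-2-en-1-one | O[C@H]1[C@H](c2ccc(O[Si](C(C)C)(C(C)C)C(C)C)cc2)C(CO[Si](C)(C)C(C)(C)C)=C(c2ccc(O[Si](C(C)C)(C(C)C)C(C)C)cc2)C1=O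
F4 | step 10 | (3R,4R,6S,7S)-4-hydroxy-6-methoxy-4,7-bis{4-[(triisopropylsilyl)oxy]phenyl}-1-oxaspiro[2.4]heptan-5-one | CO[C@H]1[C@H](c2ccc(O[Si](C(C)C)(C(C)C)C(C)C)cc2)[C@@]2(CO2)[C@](O)(c2ccc(O[Si](C(C)C)(C(C)C)C(C)C)cc2)C1=O
F5 | step 9 | (1R,3S,4S,5S)-5-({[tert-butyl(dimethyl)silyl]oxy}methyl)-3-methoxy-1,4-bis{4-[(triisopropylsilyl)oxy]phenyl}-6-oxabicyclo[3.1.0]hexan-2-one | CO[C@H]1[C@H](c2ccc(O[Si](C(C)C)(C(C)C)C(C)C)cc2)[C@@]2(CO[Si](C)(C)C(C)(C)C)O[C@@]2(c2ccc(O[Si](C(C)C)(C(C)C)C(C)C)cc2)C1=O
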